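**Retrosynthetic overview**
- The side-chain oxirane is formed last, by Shi epoxidation of C10=C11. Before that the C6–OH is unmasked (aryl ether) and a ring 3,4-epoxide is opened by chloride at C3 (trans-diaxial).
- Key disconnection C8–C9: [2,3]-Wittig rearrangement in which C8, an oxygen-bearing carbon, acts as a carbanion (reversed polarity) and attacks the vinyl terminus of a 1,1-dimethylallyl ether. Both angelates are put on the two lithium alkoxides in the same flask.
- Ring stereochemistry comes from (S)-carvone: α'-hydroxylation (trans), Mitsunobu inversion with 4-methoxyphenol (C6–O cis), Luche reduction (C5–OH cis), OH-directed epoxidation (oxirane cis).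
- The ether precursor comes from carvone by allylic chlorination and silver-assisted etherification with 2-methylbut-3-en-2-ol.
- Ring order: the carbocycle is carvone's; the ring oxirane is made in step 6 and opened in step 8; the side-chain oxirane is made in step 10.

Assumption: the sense of induction of the chiral ligand in step 7 on this substrate cannot be predicted with certainty; the (S,S)-ligand is written and its enantiomer would be used if it proved mismatched.

Locants in the names of 11–16 and F1–F3 follow the bisabolane skeleton: ring C1–C6 (side chain on C1, methyl on C4), side chain C7(=C14H2)–C8–C9–C10–C11(Me)2.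

**Step 1**
Reactants: 1 (S)-(+)-carvone
Product: 2 (5S)-5-(3-chloroprop-1-en-2-yl)-2-methylcyclohex-2-en-1-one (10-chlorocarvone)
Conditions: Ca(OCl)2, CO2 (dry ice), CH2Cl2/H2O, 0 °C
Reagents that add atoms: calcium hypochlorite, [Ca+2].[O-]Cl.[O-]Cl
Why: Ene-type allylic chlorination by HOCl formed in situ attacks only the electron-rich 1,1-disubstituted alkene (the enone C=C is inert) and gives the 2-substituted allyl chloride without touching C5.

**Step 2**
Reactants: 2 (5S)-5-(3-chloroprop-1-en-2-yl)-2-methylcyclohex-2-en-1-one; 3 2-methylbut-3-en-2-ol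
Product: 4 (5S)-2-methyl-5-{3-[(2-methylbut-3-en-2-yl)oxy]prop-1-en-2-yl}cyclohex-2-en-1-one
Conditions: AgOTf, 2,6-di-tert-butyl-4-methylpyridine, 3 (5 equiv), CH2Cl2, −20 °C → rt, dark
Reagents that add atoms: none
Why: Silver-assisted etherification (SN1/SN2 borderline) of the allylic chloride; the 2-substituted allyl cation is symmetric so only one ether can form, and the non-basic conditions avoid enolisation of the enone and its intramolecular alkylation.

**Step 3**
Reactants: 4 (5S)-2-methyl-5-{3-[(2-methylbut-3-en-2-yl)oxy]prop-1-en-2-yl}cyclohex-2-en-1-one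
Product: 6 (5R,6R)-6-hydroxy-2-methyl-5-{3-[(2-methylbut-3-en-2-yl)oxy]prop-1-en-2-yl}cyclohex-2-en-1-one (hydroxyl trans to the side chain), via lithium dienolate 5 (not isolated)
Conditions: LDA, THF, −78 °C; then 2-(phenylsulfonyl)-3-phenyloxaziridine, −78 °C; AcOH quench
Reagents that add atoms: 2-(phenylsulfonyl)-3-phenyloxaziridine, O=S(=O)(c1ccccc1)N1OC1c1ccccc1
Why: Davis hydroxylation of the kinetic α'-enolate; oxygen is delivered to the face opposite the neighbouring C5 substituent, which sets C6 trans (6R).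

**Step 4**
Reactants: 6 (5R,6R)-6-hydroxy-2-methyl-5-{3-[(2-methylbut-3-en-2-yl)oxy]prop-1-en-2-yl}cyclohex-2-en-1-one
Product: 7 (5R,6S)-6-(4-methoxyphenoxy)-2-methyl-5-{3-[(2-methylbut-3-en-2-yl)oxy]prop-1-en-2-yl}cyclohex-2-en-1-one (aryloxy cis to the side chain)
Conditions: 4-methoxyphenol, PPh3, DIAD, toluene, 0 °C → rt
Reagents that add atoms: 4-methoxyphenol, COc1ccc(O)cc1
Why: Mitsunobu etherification with SN2 inversion at the activated α-keto carbinol converts the trans ketol into the cis C6–O configuration and installs a base-stable, oxidatively removable aryl ether.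

**Step 5**
Reactants: 7 (5R,6S)-6-(4-methoxyphenoxy)-2-methyl-5-{3-[(2-methylbut-3-en-2-yl)oxy]prop-1-en-2-yl}cyclohex-2-en-1-one
Product: 8 (1R,5R,6S)-6-(4-methoxyphenoxy)-2-methyl-5-{3-[(2-methylbut-3-en-2-yl)oxy]prop-1-en-2-yl}cyclohex-2-en-1-ol (all-cis)
Conditions: NaBH4, CeCl3·7H2O, MeOH, −78 °C
Reagents that add atoms: none
Why: Luche 1,2-reduction; hydride adds axially from the face opposite the axial aryloxy group, giving the equatorial alcohol cis to both the C6 oxygen and the side chain.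

**Step 6**
Reactants: 8 (1R,5R,6S)-6-(4-methoxyphenoxy)-2-methyl-5-{3-[(2-methylbut-3-en-2-yl)oxy]prop-1-en-2-yl}cyclohex-2-en-1-ol
Product: 9 (1S,2S,3S,4R,6R)-3-(4-methoxyphenoxy)-1-methyl-4-{3-[(2-methylbut-3-en-2-yl)oxy]prop-1-en-2-yl}-7-oxabicyclo[4.1.0]heptan-2-ol (oxirane cis to the hydroxyl)
Conditions: VO(acac)2 (5 mol %), t-BuOOH, CH2Cl2, 0 °C → rt
Reagents that add atoms: tert-butyl hydroperoxide, CC(C)(C)OO
Why: Vanadium-catalysed hydroxyl-directed epoxidation delivers oxygen syn to the allylic OH; the other alkenes carry no directing hydroxyl and stay intact.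

**Step 7**
Reactants: 9 (1S,2S,3S,4R,6R)-3-(4-methoxyphenoxy)-1-methyl-4-{3-[(2-methylbut-3-en-2-yl)oxy]prop-1-en-2-yl}-7-oxabicyclo[4.1.0]heptan-2-ol; 10 angelic anhydride
Product: 13 (1R,3R,4R,5S,6S,8S)-3,4-epoxy-6-(4-methoxyphenoxy)bisabola-7(14),10-diene-5,8-diyl bis[(Z)-2-methylbut-2-enoate], via C8-lithiated lithium alkoxide 11 (not isolated), via rearranged dilithium dialkoxide 12 (not isolated)
Conditions: t-BuLi (2.3 equiv), 2,2-bis[(4S)-4-isopropyl-4,5-dihydrooxazol-2-yl]propane (1.5 equiv), Et2O/hexane, −78 °C; then 10 (3 equiv), THF, −78 → 0 °C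
Reagents that add atoms: none
Why: Proposed new method: after alkoxide formation the chiral t-BuLi·bis(oxazoline) complex removes one of the two diastereotopic C8–H atoms of the bis-allylic ether, and the resulting α-oxygenated allyl carbanion (a carbinol carbon acting as nucleophile) attacks the vinyl terminus through the five-membered [2,3]-Wittig transition state with inversion at the lithiated carbon, which forges C8–C9, moves the alkene to C10=C11 and sets 8S under ligand control, after which both lithium alkoxides are acylated by the anhydride without Z→E isomerisation; closest known reaction type: enantioselective [2,3]-Wittig rearrangement with t-BuLi/chiral bis(oxazoline) followed by acylation of a lithium alkoxide with angelic anhydride.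

**Step 8**
Reactants: 13 (1R,3R,4R,5S,6S,8S)-3,4-epoxy-6-(4-methoxyphenoxy)bisabola-7(14),10-diene-5,8-diyl bis[(Z)-2-methylbut-2-enoate]
Product: 14 (1R,3S,4S,5S,6S,8S)-3-chloro-4-hydroxy-6-(4-methoxyphenoxy)bisabola-7(14),10-diene-5,8-diyl bis[(Z)-2-methylbut-2-enoate]
Conditions: Li2CuCl4, THF, 0 °C → rt; H2O work-up
Reagents that add atoms: dilithium tetrachlorocuprate, [Li+].[Li+].Cl[Cu-2](Cl)(Cl)Cl
Why: SN2 epoxide opening by chloride at the secondary C3 in the trans-diaxial (Fürst–Plattner) sense, with inversion, gives Cl trans to the tertiary C4–OH; attack at C4 is disfavoured sterically and by the adjacent ester.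

**Step 9**
Reactants: 14 (1R,3S,4S,5S,6S,8S)-3-chloro-4-hydroxy-6-(4-methoxyphenoxy)bisabola-7(14),10-diene-5,8-diyl bis[(Z)-2-methylbut-2-enoate]
Product: 15 (1R,3S,4S,5S,6S,8S)-3-chloro-4,6-dihydroxybisabola-7(14),10-diene-5,8-diyl bis[(Z)-2-methylbut-2-enoate]
Conditions: (NH4)2Ce(NO3)6, MeCN/H2O (4:1), 0 °C
Reagents that add atoms: none
Why: Oxidative dearylation of the 4-methoxyphenyl ether; the alkyl C–O bond is not broken, so C6 keeps its configuration, and the chlorohydrin, esters and alkenes tolerate the brief acidic oxidation.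

**Step 10**
Reactants: 15 (1R,3S,4S,5S,6S,8S)-3-chloro-4,6-dihydroxybisabola-7(14),10-diene-5,8-diyl bis[(Z)-2-methylbut-2-enoate]
Product: 16 (1R,3S,4S,5S,6S,8S,10R)-3-chloro-10,11-epoxy-4,6-dihydroxybisabol-7(14)-ene-5,8-diyl bis[(Z)-2-methylbut-2-enoate] (CNP0158207.1)
Conditions: D-fructose-derived Shi ketone (3 equiv), Oxone, NaHCO3, MeCN/aq. Na2EDTA, 0 °C, pH 7–8
Reagents that add atoms: potassium peroxymonosulfate (Oxone), [K+].[O-]S(=O)(=O)OO
Why: Shi asymmetric epoxidation; the chiral dioxirane reacts only with the electron-rich trisubstituted C10=C11 alkene through the spiro transition state to give 10R, and the near-neutral pH keeps the base-sensitive chlorohydrin from closing.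

**Compound list**
1 | (S)-(+)-carvone, (5S)-2-methyl-5-(prop-1-en-2-yl)cyclohex-2-en-1-one | C=C(C)[C@H]1CC=C(C)C(=O)C1 | starting material
2 | (5S)-5-(3-chloroprop-1-en-2-yl)-2-methylcyclohex-2-en-1-one | C=C(CCl)[C@H]1CC=C(C)C(=O)C1 | intermediate
3 | 2-methylbut-3-en-2-ol | C=CC(C)(C)O | starting material
4 | (5S)-2-methyl-5-{3-[(2-methylbut-3-en-2-yl)oxy]prop-1-en-2-yl}cyclohex-2-en-1-one | C=C(COC(C)(C)C=C)[C@H]1CC=C(C)C(=O)C1 | intermediate
5 | lithium dienolate of 4 (O–Li on C1, double bonds C1=C6 and C2=C3) | [Li+].C=C(COC(C)(C)C=C)[C@H]1CC=C(C)C([O-])=C1 | intermediate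
6 | (5R,6R)-6-hydroxy-2-methyl-5-{3-[(2-methylbut-3-en-2-yl)oxy]prop-1-en-2-yl}cyclohex-2-en-1-one | C=C(COC(C)(C)C=C)[C@H]1CC=C(C)C(=O)[C@@H]1O | intermediate
7 | (5R,6S)-6-(4-methoxyphenoxy)-2-methyl-5-{3-[(2-methylbut-3-en-2-yl)oxy]prop-1-en-2-yl}cyclohex-2-en-1-one | C=C(COC(C)(C)C=C)[C@H]1CC=C(C)C(=O)[C@H]1Oc1ccc(OC)cc1 | intermediate
8 | (1R,5R,6S)-6-(4-methoxyphenoxy)-2-methyl-5-{3-[(2-methylbut-3-en-2-yl)oxy]prop-1-en-2-yl}cyclohex-2-en-1-ol | C=C(COC(C)(C)C=C)[C@H]1CC=C(C)[C@@H](O)[C@H]1Oc1ccc(OC)cc1 | intermediate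
9 | (1S,2S,3S,4R,6R)-3-(4-methoxyphenoxy)-1-methyl-4-{3-[(2-methylbut-3-en-2-yl)oxy]prop-1-en-2-yl}-7-oxabicyclo[4.1.0]heptan-2-ol | C=C(COC(C)(C)C=C)[C@H]1C[C@H]2O[C@@]2(C)[C@@H](O)[C@H]1Oc1ccc(OC)cc1 | intermediate
10 | angelic anhydride, (Z)-2-methylbut-2-enoic anhydride | C/C=C(/C)C(=O)OC(=O)/C(C)=C\C | starting material
11 | dilithium species of 9: 5-olate and C8 carbanion (C8 configurationally labile) | [Li+].[Li+].C=C([CH-]OC(C)(C)C=C)[C@H]1C[C@H]2O[C@@]2(C)[C@@H]([O-])[C@H]1Oc1ccc(OC)cc1 | intermediate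
12 | dilithium (1R,3R,4S,5S,6S,8S)-3,4-epoxy-6-(4-methoxyphenoxy)bisabola-7(14),10-diene-5,8-diolate | [Li+].[Li+].C=C([C@H](CC=C(C)C)[O-])[C@H]1C[C@H]2O[C@@]2(C)[C@@H]([O-])[C@H]1Oc1ccc(OC)cc1 | intermediate
13 | (1R,3R,4R,5S,6S,8S)-3,4-epoxy-6-(4-methoxyphenoxy)bisabola-7(14),10-diene-5,8-diyl bis[(Z)-2-methylbut-2-enoate] | C=C([C@H](CC=C(C)C)OC(=O)/C(C)=C\C)[C@H]1C[C@H]2O[C@@]2(C)[C@@H](OC(=O)/C(C)=C\C)[C@H]1Oc1ccc(OC)cc1 | intermediate
14 | (1R,3S,4S,5S,6S,8S)-3-chloro-4-hydroxy-6-(4-methoxyphenoxy)bisabola-7(14),10-diene-5,8-diyl bis[(Z)-2-methylbut-2-enoate] | C=C([C@H](CC=C(C)C)OC(=O)/C(C)=C\C)[C@H]1C[C@H](Cl)[C@@](C)(O)[C@@H](OC(=O)/C(C)=C\C)[C@H]1Oc1ccc(OC)cc1 | intermediate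
15 | (1R,3S,4S,5S,6S,8S)-3-chloro-4,6-dihydroxybisabola-7(14),10-diene-5,8-diyl bis[(Z)-2-methylbut-2-enoate] | C=C([C@H](CC=C(C)C)OC(=O)/C(C)=C\C)[C@H]1C[C@H](Cl)[C@@](C)(O)[C@@H](OC(=O)/C(C)=C\C)[C@H]1O | intermediate
16 | (1R,3S,4S,5S,6S,8S,10R)-3-chloro-10,11-epoxy-4,6-dihydroxybisabol-7(14)-ene-5,8-diyl bis[(Z)-2-methylbut-2-enoate] (CNP0158207.1) | C=C([C@H](C[C@H]1OC1(C)C)OC(=O)/C(C)=C\C)[C@H]1C[C@H](Cl)[C@@](C)(O)[C@@H](OC(=O)/C(C)=C\C)[C@H]1O | target

**Total step count:** 10. **Longest linear sequence:** 10 steps (from 1).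

**Steps most likely to fail**

Step 7 is the main risk. The diastereoselectivity at C8 under ligand control is untested on a chiral substrate that also carries a lithium alkoxide, and the oxirane must survive the organolithium. The fallback sets out from 9 and returns at 13. The rearrangement is run with n-BuLi alone in THF at −78 °C and quenched with NH4Cl, giving the C8-epimeric epoxy diol F1. MnO2 in CH2Cl2 oxidises only the allylic C8 carbinol to the α-methylene ketone F2. (R)-Me-CBS with catecholborane at −78 °C reduces this to the (8S)-epoxy diol F3. LiHMDS and 10 in THF then give 13.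

Step 4 is the second risk. The oxyphosphonium of the hindered α-ketol may eliminate, or the cis product may epimerise back to trans. The fallback sets out from 4 and returns at 7, bypassing 6. LDA/TMSCl gives the trimethylsilyl dienol ether F4. NBS brominates it opposite to the side chain to give the trans-6-bromo ketone F5. Caesium 4-methoxyphenoxide in DMF at 0 °C displaces bromide with inversion to give 7.

Step 2 is the third risk. A hindered tertiary allylic alcohol is a poor nucleophile, and silver-promoted ionisation may be sluggish for a chloride. The fallback sets out from 2 and 3 and returns at 4. Alcohol 3 is converted with Et2Zn (0.5 equiv) to zinc bis(2-methylbut-3-en-2-olate) F6. This is coupled with 2 under Pd(OAc)2/2-(di-tert-butylphosphino)biphenyl catalysis in THF at rt, through the symmetric π-allylpalladium intermediate.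

**Further compounds**
F1 | step 7 | (1R,3R,4S,5S,6S,8RS)-3,4-epoxy-6-(4-methoxyphenoxy)bisabola-7(14),10-diene-5,8-diol (C8 epimers) | C=C(C(CC=C(C)C)O)[C@H]1C[C@H]2O[C@@]2(C)[C@@H](O)[C@H]1Oc1ccc(OC)cc1
F2 | step 7 | (1R,3R,4S,5S,6S)-3,4-epoxy-5-hydroxy-6-(4-methoxyphenoxy)bisabola-7(14),10-dien-8-one | C=C(C(=O)CC=C(C)C)[C@H]1C[C@H]2O[C@@]2(C)[C@@H](O)[C@H]1Oc1ccc(OC)cc1
F3 | step 7 | (1R,3R,4S,5S,6S,8S)-3,4-epoxy-6-(4-methoxyphenoxy)bisabola-7(14),10-diene-5,8-diol | C=C([C@H](CC=C(C)C)O)[C@H]1C[C@H]2O[C@@]2(C)[C@@H](O)[C@H]1Oc1ccc(OC)cc1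
F4 | step 4 | trimethyl{[(3S)-6-methyl-3-{3-[(2-methylbut-3-en-2-yl)oxy]prop-1-en-2-yl}cyclohexa-1,5-dien-1-yl]oxy}silane | C=C(COC(C)(C)C=C)[C@H]1CC=C(C)C(O[Si](C)(C)C)=C1
F5 | step 4 | (5R,6R)-6-bromo-2-methyl-5-{3-[(2-methylbut-3-en-2-yl)oxy]prop-1-en-2-yl}cyclohex-2-en-1-one | C=C(COC(C)(C)C=C)[C@H]1CC=C(C)C(=O)[C@@H]1Br
F6 | step 2 | zinc bis(2-methylbut-3-en-2-olate) | [Zn+2].[O-]C(C)(C)C=C.[O-]C(C)(C)C=C
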